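The plan rests on the aryl ether bond O1–C2 of the dihydrobenzofuran. C2 is the para-hydroxybenzylic carbon of ring D (the 2-aryl group) and O1 sits on ring C (the benzo ring) ortho to the carbon that carries C3. Acid therefore turns an open triol bisphenol, made by an Evans syn-aldol and holding only the C3 stereocentre of consequence, into the ring D para-quinone methide, which the ring C phenol captures: one operation closes the furan ring and sets C2 trans to C3 from either carbinol epimer. The same imide gives the open unit by an anti-aldol; the halves are joined by trans-selective alkylation of an (R)-β-substituted butyrolactone.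

Key step: step 8

Remark on the chemistry: ring A is the guaiacyl ring on the carbinol carbon of the open unit and ring B the ring that carries this unit; 1 is taken as purchasable; where the sense of induction of a chiral ligand or auxiliary is stated (steps 13 and 15), the antipode meant is the one that delivers the configuration written.

Step 1
Reactants: 1 methyl 3-bromo-4-hydroxy-5-methoxybenzoate
Product: 2 methyl 4-(benzyloxy)-3-bromo-5-methoxybenzoate
Conditions: BnBr, K2CO3, DMF, rt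
Reagents that add atoms: benzyl bromide, BrCc1ccccc1
Why: Williamson ether synthesis, in which the phenoxide of 1 displaces bromide and so masks the phenol that becomes O1 in one branch and the ring B phenol in the other.

Step 2
Reactants: 2 methyl 4-(benzyloxy)-3-bromo-5-methoxybenzoate
Product: 3 methyl 4-(benzyloxy)-3-(2-tert-butoxy-2-oxoethyl)-5-methoxybenzoate
Conditions: BrZnCH2CO2tBu (1.3 equiv), Pd(dba)2 (2 mol%), Q-Phos (2 mol%), THF, rt
Reagents that add atoms: (2-tert-butoxy-2-oxoethyl)zinc bromide, CC(C)(C)OC(=O)C[Zn]Br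
Why: Palladium-catalysed coupling of a Reformatsky reagent with an aryl bromide (Negishi-type arylation of a zinc ester enolate), which tolerates the methyl ester and installs the two carbons that become C3 and its hydroxymethyl group.

Step 3
Reactants: 3 methyl 4-(benzyloxy)-3-(2-tert-butoxy-2-oxoethyl)-5-methoxybenzoate
Product: 4 [2-(benzyloxy)-3-methoxy-5-(methoxycarbonyl)phenyl]acetic acid
Conditions: TFA, CH2Cl2, 0 °C to rt
Reagents that add atoms: none
Why: Acidolysis of the tert-butyl ester, with loss of the tert-butyl cation as 2-methylpropene, should leave the methyl benzoate and the aryl benzyl ether untouched.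

Step 4
Reactants: 4 [2-(benzyloxy)-3-methoxy-5-(methoxycarbonyl)phenyl]acetic acid; 5 (4S)-4-benzyl-1,3-oxazolidin-2-one
Product: 7 methyl 4-(benzyloxy)-3-{2-[(4S)-4-benzyl-2-oxo-1,3-oxazolidin-3-yl]-2-oxoethyl}-5-methoxybenzoate, via mixed pivalic anhydride 6 (not isolated)
Conditions: PivCl, Et3N, THF, −20 °C; then LiCl and 5, −20 °C to rt
Reagents that add atoms: pivaloyl chloride, CC(C)(C)C(Cl)=O (its atoms are carried only by intermediate 6)
Why: Mixed-anhydride N-acylation of an Evans oxazolidinone, the nitrogen attacking the unhindered arylacetyl carbonyl of 6.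

Step 5
Reactants: 7 methyl 4-(benzyloxy)-3-{2-[(4S)-4-benzyl-2-oxo-1,3-oxazolidin-3-yl]-2-oxoethyl}-5-methoxybenzoate; 8 4-(benzyloxy)-3-methoxybenzaldehyde
Product: 10 methyl 4-(benzyloxy)-3-{(2S,3S)-1-[(4S)-4-benzyl-2-oxo-1,3-oxazolidin-3-yl]-3-[4-(benzyloxy)-3-methoxyphenyl]-3-hydroxy-1-oxopropan-2-yl}-5-methoxybenzoate, via dibutylboron Z-enolate 9 (not isolated)
Conditions: Bu2BOTf (1.2 equiv), iPr2NEt (1.4 equiv), CH2Cl2, −78 to 0 °C; then 8, −78 to 0 °C; then pH 7 buffer, MeOH, 30% H2O2, 0 °C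
Reagents that add atoms: dibutylboron trifluoromethanesulfonate, CCCCB(CCCC)OS(=O)(=O)C(F)(F)F (boron and butyl groups only in intermediate 9)
Why: Evans boron syn-aldol reaction, in which the Z-enolate 9 reacts through a closed Zimmerman–Traxler chair with the auxiliary carbonyl turned away from boron, so that the auxiliary benzyl group fixes the enolate face and sets the aryl-bearing carbon (the future C3) and the carbinol carbon as the 2S,3S syn pair.

Step 6
Reactants: 10 methyl 4-(benzyloxy)-3-{(2S,3S)-1-[(4S)-4-benzyl-2-oxo-1,3-oxazolidin-3-yl]-3-[4-(benzyloxy)-3-methoxyphenyl]-3-hydroxy-1-oxopropan-2-yl}-5-methoxybenzoate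
Product: 11 methyl 4-(benzyloxy)-3-{(1S,2R)-1-[4-(benzyloxy)-3-methoxyphenyl]-1,3-dihydroxypropan-2-yl}-5-methoxybenzoate
Conditions: LiBH4 (1.5 equiv), MeOH (1.5 equiv), THF, 0 °C; aqueous NH4Cl
Reagents that add atoms: none
Why: Reductive cleavage of the N-acyl oxazolidinone by LiBH4, which should attack the activated exocyclic imide carbonyl much faster than the methyl benzoate and release the auxiliary.

Step 7
Reactants: 11 methyl 4-(benzyloxy)-3-{(1S,2R)-1-[4-(benzyloxy)-3-methoxyphenyl]-1,3-dihydroxypropan-2-yl}-5-methoxybenzoate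
Product: 12 methyl 3-[(1S,2R)-1,3-dihydroxy-1-(4-hydroxy-3-methoxyphenyl)propan-2-yl]-4-hydroxy-5-methoxybenzoate
Conditions: H2 (1 atm), Pd/C (10%), EtOAc, rt; filtrate used at once
Reagents that add atoms: none
Why: Catalytic hydrogenolysis of the two aryl benzyl ethers under neutral conditions should free both phenols while the benzylic hydroxyl, a poor leaving group without acid, is kept.

Step 8
Reactants: 12 methyl 3-[(1S,2R)-1,3-dihydroxy-1-(4-hydroxy-3-methoxyphenyl)propan-2-yl]-4-hydroxy-5-methoxybenzoate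
Product: 14 methyl (2S,3R)-2-(4-hydroxy-3-methoxyphenyl)-3-(hydroxymethyl)-7-methoxy-2,3-dihydro-1-benzofuran-5-carboxylate, via para-quinone methide 13 (not isolated)
Conditions: TsOH·H2O (10 mol%), CH2Cl2–THF (9:1, 0.01 M), 0 °C to rt
Reagents that add atoms: none
Why: Brønsted acid should ionise only the para-hydroxybenzylic carbinol of 12 (the primary alcohol cannot ionise), and loss of water gives the ring D para-quinone methide 13, whose exocyclic carbon, the future C2, is the electrophilic end of a vinylogous enone. The ring C phenol oxygen, the future O1, held ortho to the carbon that bears C3, adds to it in an intramolecular oxa-1,6-conjugate addition that rearomatises ring D; the closest known reaction type is the acid-mediated quinone methide cyclisation of 1-aryl-2-(2-hydroxyaryl)propane-1,3-diols, the biomimetic phenylcoumaran closure. The dihydrofuran ring closes in the 5-exo-trig mode, the attacked alkene carbon lying in the new ring and the other alkene carbon outside it. The new stereocentre C2 is controlled by C3: the aryl group takes the ring face opposite to the hydroxymethyl group, both through minimised allylic strain in 13 and because closure is reversible under acid and the trans isomer is the more stable, so 3R gives 2S. The carbinol configuration of 12 is erased in 13, so both aldol epimers converge on one product. The step needs capture by the phenol rather than oxetane formation by the primary alcohol or intermolecular capture, which the five-membered ring size and high dilution secure, and it needs ring C to stay un-ionised, which its ester group secures.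

Step 9
Reactants: 14 methyl (2S,3R)-2-(4-hydroxy-3-methoxyphenyl)-3-(hydroxymethyl)-7-methoxy-2,3-dihydro-1-benzofuran-5-carboxylate
Product: 15 methyl (2S,3R)-2-[4-(benzyloxy)-3-methoxyphenyl]-3-[(benzyloxy)methyl]-7-methoxy-2,3-dihydro-1-benzofuran-5-carboxylate
Conditions: NaH (2.5 equiv), BnBr (2.4 equiv), DMF, 0 °C to rt
Reagents that add atoms: benzyl bromide, BrCc1ccccc1
Why: Williamson ether synthesis on the phenoxide and the primary alkoxide should protect both hydroxyls as benzyl ethers for the later enolate chemistry and the single final hydrogenolysis.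

Step 10
Reactants: 15 methyl (2S,3R)-2-[4-(benzyloxy)-3-methoxyphenyl]-3-[(benzyloxy)methyl]-7-methoxy-2,3-dihydro-1-benzofuran-5-carboxylate
Product: 16 {(2S,3R)-2-[4-(benzyloxy)-3-methoxyphenyl]-3-[(benzyloxy)methyl]-7-methoxy-2,3-dihydro-1-benzofuran-5-yl}methanol
Conditions: iBu2AlH (2.5 equiv), CH2Cl2, −78 to 0 °C; Rochelle salt work-up
Reagents that add atoms: none
Why: Ester reduction by two hydride transfers from iBu2AlH should give the benzylic alcohol while the ethers and the dihydrobenzofuran stay inert.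

Step 11
Reactants: 16 {(2S,3R)-2-[4-(benzyloxy)-3-methoxyphenyl]-3-[(benzyloxy)methyl]-7-methoxy-2,3-dihydro-1-benzofuran-5-yl}methanol
Product: 17 (2S,3R)-2-[4-(benzyloxy)-3-methoxyphenyl]-3-[(benzyloxy)methyl]-7-methoxy-2,3-dihydro-1-benzofuran-5-carbaldehyde
Conditions: MnO2 (activated, excess), CH2Cl2, rt
Reagents that add atoms: none
Why: MnO2 oxidation is selective for the benzylic alcohol and should stop at the aldehyde.

Step 12
Reactants: 17 (2S,3R)-2-[4-(benzyloxy)-3-methoxyphenyl]-3-[(benzyloxy)methyl]-7-methoxy-2,3-dihydro-1-benzofuran-5-carbaldehyde; 18 dimethyl succinate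
Product: 19 (3E)-4-{(2S,3R)-2-[4-(benzyloxy)-3-methoxyphenyl]-3-[(benzyloxy)methyl]-7-methoxy-2,3-dihydro-1-benzofuran-5-yl}-3-(methoxycarbonyl)but-3-enoic acid
Conditions: NaOMe (2 equiv), MeOH, reflux; then aqueous HCl
Reagents that add atoms: none
Why: Stobbe condensation, in which the succinate enolate adds to the aldehyde and the paraconate lactone opens by elimination to the E alkylidene half-ester with the free acid on the methylene arm.

Step 13
Reactants: 19 (3E)-4-{(2S,3R)-2-[4-(benzyloxy)-3-methoxyphenyl]-3-[(benzyloxy)methyl]-7-methoxy-2,3-dihydro-1-benzofuran-5-yl}-3-(methoxycarbonyl)but-3-enoic acid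
Product: 20 (3R)-4-{(2S,3R)-2-[4-(benzyloxy)-3-methoxyphenyl]-3-[(benzyloxy)methyl]-7-methoxy-2,3-dihydro-1-benzofuran-5-yl}-3-(methoxycarbonyl)butanoic acid
Conditions: H2 (5 atm), [Rh(cod)2]BF4 (1 mol%), (S,S)-Et-DuPhos (1.1 mol%), Et3N (1 equiv), MeOH, rt
Reagents that add atoms: none
Why: Rhodium-catalysed asymmetric hydrogenation of an itaconate-type half-ester, in which carboxylate and alkene chelate the metal and the chiral bisphospholane selects the alkene face, should set the future lactone β-carbon as R under catalyst control, the remote dihydrobenzofuran centres not interfering.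

Step 14
Reactants: 20 (3R)-4-{(2S,3R)-2-[4-(benzyloxy)-3-methoxyphenyl]-3-[(benzyloxy)methyl]-7-methoxy-2,3-dihydro-1-benzofuran-5-yl}-3-(methoxycarbonyl)butanoic acid
Product: 22 (4R)-4-({(2S,3R)-2-[4-(benzyloxy)-3-methoxyphenyl]-3-[(benzyloxy)methyl]-7-methoxy-2,3-dihydro-1-benzofuran-5-yl}methyl)oxolan-2-one, via hydroxy acid 21 (not isolated)
Conditions: LiOH·H2O (1.0 equiv), THF–H2O, then dried; LiBH4 (2 equiv), THF, 0 °C to rt; then 2 M HCl, rt
Reagents that add atoms: none
Why: Chemoselective borohydride reduction of the methyl ester beside the lithium carboxylate, then acid-promoted lactonisation of the γ-hydroxy acid 21, should carry the stereocentre unchanged into the (R)-β-substituted γ-butyrolactone.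

Step 15
Reactants: 7 methyl 4-(benzyloxy)-3-{2-[(4S)-4-benzyl-2-oxo-1,3-oxazolidin-3-yl]-2-oxoethyl}-5-methoxybenzoate; 8 4-(benzyloxy)-3-methoxybenzaldehyde
Product: 24 methyl 4-(benzyloxy)-3-{(2R,3S)-1-[(4S)-4-benzyl-2-oxo-1,3-oxazolidin-3-yl]-3-[4-(benzyloxy)-3-methoxyphenyl]-3-hydroxy-1-oxopropan-2-yl}-5-methoxybenzoate, via trimethylsilyl ether 23 (not isolated)
Conditions: MgCl2 (20 mol%), Et3N (2 equiv), Me3SiCl (1.5 equiv), EtOAc, rt; then TFA–MeOH, 0 °C
Reagents that add atoms: chlorotrimethylsilane, C[Si](C)(C)Cl (silyl group only in intermediate 23)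
Why: Evans magnesium-halide-catalysed direct anti-aldol reaction, in which soft enolisation gives a magnesium-chelated Z-enolate that meets the aldehyde on the face away from the auxiliary benzyl group through a boat transition state, so the α-carbon is set opposite to that from the boron aldol and the carbinol anti to it (2R,3S), silylation driving turnover and the silyl ether 23 being cleaved on work-up.

Step 16
Reactants: 24 methyl 4-(benzyloxy)-3-{(2R,3S)-1-[(4S)-4-benzyl-2-oxo-1,3-oxazolidin-3-yl]-3-[4-(benzyloxy)-3-methoxyphenyl]-3-hydroxy-1-oxopropan-2-yl}-5-methoxybenzoate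
Product: 25 (1S,2S)-1-[4-(benzyloxy)-3-methoxyphenyl]-2-[2-(benzyloxy)-5-(hydroxymethyl)-3-methoxyphenyl]propane-1,3-diol
Conditions: LiAlH4 (4 equiv), THF, −10 to 0 °C; aqueous NaOH work-up
Reagents that add atoms: none
Why: Hydride reduction with LiAlH4 should cleave the auxiliary reductively and reduce the benzoate in the same operation, giving the anti triol without touching the two stereocentres.

Step 17
Reactants: 25 (1S,2S)-1-[4-(benzyloxy)-3-methoxyphenyl]-2-[2-(benzyloxy)-5-(hydroxymethyl)-3-methoxyphenyl]propane-1,3-diol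
Product: 26 {4-(benzyloxy)-3-[(2S,4S,5S)-4-[4-(benzyloxy)-3-methoxyphenyl]-2-phenyl-1,3-dioxan-5-yl]-5-methoxyphenyl}methanol
Conditions: PhCH(OMe)2 (1.2 equiv), PPTS (10 mol%), 4 Å molecular sieves, CH2Cl2, rt
Reagents that add atoms: benzaldehyde dimethyl acetal, COC(OC)c1ccccc1
Why: Acid-catalysed transacetalisation, in which only the 1,3-diol can form a six-membered benzylidene acetal that settles as the all-equatorial chair, fixing the acetal carbon as S under thermodynamic control and leaving the benzylic primary alcohol free.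

Step 18
Reactants: 26 {4-(benzyloxy)-3-[(2S,4S,5S)-4-[4-(benzyloxy)-3-methoxyphenyl]-2-phenyl-1,3-dioxan-5-yl]-5-methoxyphenyl}methanol
Product: 27 (2S,4S,5S)-5-[2-(benzyloxy)-5-(bromomethyl)-3-methoxyphenyl]-4-[4-(benzyloxy)-3-methoxyphenyl]-2-phenyl-1,3-dioxane
Conditions: CBr4, PPh3, CH2Cl2, 0 °C; used directly
Reagents that add atoms: carbon tetrabromide, BrC(Br)(Br)Br
Why: Appel reaction should convert the remaining primary benzylic alcohol into the bromide under neutral conditions that spare the acetal.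

Step 19
Reactants: 22 (4R)-4-({(2S,3R)-2-[4-(benzyloxy)-3-methoxyphenyl]-3-[(benzyloxy)methyl]-7-methoxy-2,3-dihydro-1-benzofuran-5-yl}methyl)oxolan-2-one; 27 (2S,4S,5S)-5-[2-(benzyloxy)-5-(bromomethyl)-3-methoxyphenyl]-4-[4-(benzyloxy)-3-methoxyphenyl]-2-phenyl-1,3-dioxane
Product: 29 (3R,4R)-3-{4-(benzyloxy)-3-[(2S,4S,5S)-4-[4-(benzyloxy)-3-methoxyphenyl]-2-phenyl-1,3-dioxan-5-yl]-5-methoxybenzyl}-4-({(2S,3R)-2-[4-(benzyloxy)-3-methoxyphenyl]-3-[(benzyloxy)methyl]-7-methoxy-2,3-dihydro-1-benzofuran-5-yl}methyl)oxolan-2-one, via lithium enolate 28 (not isolated)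
Conditions: LiN(SiMe3)2 (1.1 equiv), THF, −78 °C; then 27, DMPU, −78 to −30 °C
Reagents that add atoms: lithium bis(trimethylsilyl)amide, [Li+].C[Si](C)(C)[N-][Si](C)(C)C (lithium only in intermediate 28)
Why: Alkylation of a γ-butyrolactone lithium enolate, in which the bromide approaches 28 anti to the β-substituent, should give the trans 3,4-disubstituted lactone and set the α-carbon as R by substrate control.

Step 20
Reactants: 29 (3R,4R)-3-{4-(benzyloxy)-3-[(2S,4S,5S)-4-[4-(benzyloxy)-3-methoxyphenyl]-2-phenyl-1,3-dioxan-5-yl]-5-methoxybenzyl}-4-({(2S,3R)-2-[4-(benzyloxy)-3-methoxyphenyl]-3-[(benzyloxy)methyl]-7-methoxy-2,3-dihydro-1-benzofuran-5-yl}methyl)oxolan-2-one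
Product: 30 (3R,4R)-3-{3-[(1S,2S)-1,3-dihydroxy-1-(4-hydroxy-3-methoxyphenyl)propan-2-yl]-4-hydroxy-5-methoxybenzyl}-4-{[(2S,3R)-2-(4-hydroxy-3-methoxyphenyl)-3-(hydroxymethyl)-7-methoxy-2,3-dihydro-1-benzofuran-5-yl]methyl}oxolan-2-one
Conditions: H2 (1 atm), Pd/C (10%), EtOAc–MeOH (1:1), rt, stopped at full conversion; acid-free work-up
Reagents that add atoms: none
Why: Global hydrogenolysis should cleave the four benzyl ethers and the benzylidene acetal under neutral conditions, so the ortho-phenol and para-hydroxybenzylic alcohol of the open unit never meet acid and cannot close to a second dihydrobenzofuran.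

Compound list

1 | methyl 3-bromo-4-hydroxy-5-methoxybenzoate | COC(=O)c1cc(Br)c(O)c(OC)c1 | starting material
2 | methyl 4-(benzyloxy)-3-bromo-5-methoxybenzoate | COC(=O)c1cc(Br)c(OCc2ccccc2)c(OC)c1 | intermediate
3 | methyl 4-(benzyloxy)-3-(2-tert-butoxy-2-oxoethyl)-5-methoxybenzoate | COC(=O)c1cc(CC(=O)OC(C)(C)C)c(OCc2ccccc2)c(OC)c1 | intermediate
4 | [2-(benzyloxy)-3-methoxy-5-(methoxycarbonyl)phenyl]acetic acid | COC(=O)c1cc(CC(O)=O)c(OCc2ccccc2)c(OC)c1 | intermediate
5 | (4S)-4-benzyl-1,3-oxazolidin-2-one | O=C1OC[C@H](Cc2ccccc2)N1 | starting material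
6 | mixed anhydride of 4 with pivalic acid | COC(=O)c1cc(CC(=O)OC(=O)C(C)(C)C)c(OCc2ccccc2)c(OC)c1 | intermediate
7 | methyl 4-(benzyloxy)-3-{2-[(4S)-4-benzyl-2-oxo-1,3-oxazolidin-3-yl]-2-oxoethyl}-5-methoxybenzoate | COC(=O)c1cc(CC(=O)N2[C@@H](Cc3ccccc3)COC2=O)c(OCc2ccccc2)c(OC)c1 | intermediate
8 | 4-(benzyloxy)-3-methoxybenzaldehyde | COc1cc(C=O)ccc1OCc1ccccc1 | starting material
9 | dibutylboron Z-enolate of 7 (boron oxygen and aryl group on the same side of the enolate double bond) | CCCCB(CCCC)O/C(=C\c1cc(C(=O)OC)cc(OC)c1OCc1ccccc1)N1[C@@H](Cc2ccccc2)COC1=O | intermediate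
10 | methyl 4-(benzyloxy)-3-{(2S,3S)-1-[(4S)-4-benzyl-2-oxo-1,3-oxazolidin-3-yl]-3-[4-(benzyloxy)-3-methoxyphenyl]-3-hydroxy-1-oxopropan-2-yl}-5-methoxybenzoate (syn aldol) | COc1cc([C@@H](O)[C@@H](C(=O)N2[C@@H](Cc3ccccc3)COC2=O)c2cc(C(=O)OC)cc(OC)c2OCc2ccccc2)ccc1OCc1ccccc1 | intermediate
11 | methyl 4-(benzyloxy)-3-{(1S,2R)-1-[4-(benzyloxy)-3-methoxyphenyl]-1,3-dihydroxypropan-2-yl}-5-methoxybenzoate | COc1cc([C@@H](O)[C@@H](CO)c2cc(C(=O)OC)cc(OC)c2OCc2ccccc2)ccc1OCc1ccccc1 | intermediate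
12 | methyl 3-[(1S,2R)-1,3-dihydroxy-1-(4-hydroxy-3-methoxyphenyl)propan-2-yl]-4-hydroxy-5-methoxybenzoate | COc1cc([C@@H](O)[C@@H](CO)c2cc(C(=O)OC)cc(OC)c2O)ccc1O | intermediate
13 | methyl 4-hydroxy-3-[(2R)-1-hydroxy-3-(3-methoxy-4-oxocyclohexa-2,5-dien-1-ylidene)propan-2-yl]-5-methoxybenzoate (para-quinone methide; one alkene geometry drawn, both close alike) | COC1=C/C(=C\[C@@H](CO)c2cc(C(=O)OC)cc(OC)c2O)C=CC1=O | intermediate
14 | methyl (2S,3R)-2-(4-hydroxy-3-methoxyphenyl)-3-(hydroxymethyl)-7-methoxy-2,3-dihydro-1-benzofuran-5-carboxylate | COC(=O)c1cc(OC)c2c(c1)[C@H](CO)[C@@H](c1ccc(O)c(OC)c1)O2 | intermediate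
15 | methyl (2S,3R)-2-[4-(benzyloxy)-3-methoxyphenyl]-3-[(benzyloxy)methyl]-7-methoxy-2,3-dihydro-1-benzofuran-5-carboxylate | COC(=O)c1cc(OC)c2c(c1)[C@H](COCc1ccccc1)[C@@H](c1ccc(OCc3ccccc3)c(OC)c1)O2 | intermediate
16 | {(2S,3R)-2-[4-(benzyloxy)-3-methoxyphenyl]-3-[(benzyloxy)methyl]-7-methoxy-2,3-dihydro-1-benzofuran-5-yl}methanol | OCc1cc(OC)c2c(c1)[C@H](COCc1ccccc1)[C@@H](c1ccc(OCc3ccccc3)c(OC)c1)O2 | intermediate
17 | (2S,3R)-2-[4-(benzyloxy)-3-methoxyphenyl]-3-[(benzyloxy)methyl]-7-methoxy-2,3-dihydro-1-benzofuran-5-carbaldehyde | O=Cc1cc(OC)c2c(c1)[C@H](COCc1ccccc1)[C@@H](c1ccc(OCc3ccccc3)c(OC)c1)O2 | intermediate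
18 | dimethyl succinate | COC(=O)CCC(=O)OC | starting material
19 | (3E)-4-{(2S,3R)-2-[4-(benzyloxy)-3-methoxyphenyl]-3-[(benzyloxy)methyl]-7-methoxy-2,3-dihydro-1-benzofuran-5-yl}-3-(methoxycarbonyl)but-3-enoic acid | COC(=O)/C(CC(O)=O)=C/c1cc(OC)c2c(c1)[C@H](COCc1ccccc1)[C@@H](c1ccc(OCc3ccccc3)c(OC)c1)O2 | intermediate
20 | (3R)-4-{(2S,3R)-2-[4-(benzyloxy)-3-methoxyphenyl]-3-[(benzyloxy)methyl]-7-methoxy-2,3-dihydro-1-benzofuran-5-yl}-3-(methoxycarbonyl)butanoic acid | OC(=O)C[C@H](C(=O)OC)Cc1cc(OC)c2c(c1)[C@H](COCc1ccccc1)[C@@H](c1ccc(OCc3ccccc3)c(OC)c1)O2 | intermediate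
21 | (3R)-4-{(2S,3R)-2-[4-(benzyloxy)-3-methoxyphenyl]-3-[(benzyloxy)methyl]-7-methoxy-2,3-dihydro-1-benzofuran-5-yl}-3-(hydroxymethyl)butanoic acid | OC(=O)C[C@H](CO)Cc1cc(OC)c2c(c1)[C@H](COCc1ccccc1)[C@@H](c1ccc(OCc3ccccc3)c(OC)c1)O2 | intermediate
22 | (4R)-4-({(2S,3R)-2-[4-(benzyloxy)-3-methoxyphenyl]-3-[(benzyloxy)methyl]-7-methoxy-2,3-dihydro-1-benzofuran-5-yl}methyl)oxolan-2-one | O=C1C[C@@H](Cc2cc(OC)c3c(c2)[C@H](COCc2ccccc2)[C@@H](c2ccc(OCc4ccccc4)c(OC)c2)O3)CO1 | intermediate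
23 | trimethylsilyl ether of 24 at the carbinol oxygen (2R,3S) | COc1cc([C@@H](O[Si](C)(C)C)[C@H](C(=O)N2[C@@H](Cc3ccccc3)COC2=O)c2cc(C(=O)OC)cc(OC)c2OCc2ccccc2)ccc1OCc1ccccc1 | intermediate
24 | methyl 4-(benzyloxy)-3-{(2R,3S)-1-[(4S)-4-benzyl-2-oxo-1,3-oxazolidin-3-yl]-3-[4-(benzyloxy)-3-methoxyphenyl]-3-hydroxy-1-oxopropan-2-yl}-5-methoxybenzoate (anti aldol) | COc1cc([C@@H](O)[C@H](C(=O)N2[C@@H](Cc3ccccc3)COC2=O)c2cc(C(=O)OC)cc(OC)c2OCc2ccccc2)ccc1OCc1ccccc1 | intermediate
25 | (1S,2S)-1-[4-(benzyloxy)-3-methoxyphenyl]-2-[2-(benzyloxy)-5-(hydroxymethyl)-3-methoxyphenyl]propane-1,3-diol | COc1cc([C@@H](O)[C@H](CO)c2cc(CO)cc(OC)c2OCc2ccccc2)ccc1OCc1ccccc1 | intermediate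
26 | {4-(benzyloxy)-3-[(2S,4S,5S)-4-[4-(benzyloxy)-3-methoxyphenyl]-2-phenyl-1,3-dioxan-5-yl]-5-methoxyphenyl}methanol (all three ring substituents equatorial) | OCc1cc(OC)c(OCc2ccccc2)c(c1)[C@H]1CO[C@H](c2ccccc2)O[C@@H]1c1ccc(OCc2ccccc2)c(OC)c1 | intermediate
27 | (2S,4S,5S)-5-[2-(benzyloxy)-5-(bromomethyl)-3-methoxyphenyl]-4-[4-(benzyloxy)-3-methoxyphenyl]-2-phenyl-1,3-dioxane | BrCc1cc(OC)c(OCc2ccccc2)c(c1)[C@H]1CO[C@H](c2ccccc2)O[C@@H]1c1ccc(OCc2ccccc2)c(OC)c1 | intermediate
28 | lithium enolate of 22 | [Li]OC1=C[C@@H](Cc2cc(OC)c3c(c2)[C@H](COCc2ccccc2)[C@@H](c2ccc(OCc4ccccc4)c(OC)c2)O3)CO1 | intermediate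
29 | (3R,4R)-3-{4-(benzyloxy)-3-[(2S,4S,5S)-4-[4-(benzyloxy)-3-methoxyphenyl]-2-phenyl-1,3-dioxan-5-yl]-5-methoxybenzyl}-4-({(2S,3R)-2-[4-(benzyloxy)-3-methoxyphenyl]-3-[(benzyloxy)methyl]-7-methoxy-2,3-dihydro-1-benzofuran-5-yl}methyl)oxolan-2-one | O=C1OC[C@H](Cc2cc(OC)c3c(c2)[C@H](COCc2ccccc2)[C@@H](c2ccc(OCc4ccccc4)c(OC)c2)O3)[C@H]1Cc1cc(OC)c(OCc2ccccc2)c(c1)[C@H]1CO[C@H](c2ccccc2)O[C@@H]1c1ccc(OCc2ccccc2)c(OC)c1 | intermediate
30 | (3R,4R)-3-{3-[(1S,2S)-1,3-dihydroxy-1-(4-hydroxy-3-methoxyphenyl)propan-2-yl]-4-hydroxy-5-methoxybenzyl}-4-{[(2S,3R)-2-(4-hydroxy-3-methoxyphenyl)-3-(hydroxymethyl)-7-methoxy-2,3-dihydro-1-benzofuran-5-yl]methyl}oxolan-2-one | COc1cc([C@@H](O)[C@H](CO)c2cc(C[C@H]3C(=O)OC[C@@H]3Cc3cc(OC)c4c(c3)[C@H](CO)[C@@H](c3ccc(O)c(OC)c3)O4)cc(OC)c2O)ccc1O | target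

Total step count: 20.
Longest linear sequence: 16 steps (steps 1 to 14, then 19 and 20).

Steps most likely to fail

1. Step 15 (anti-aldol). The process at risk is reversible enolisation of the acidic α-aryl imide and retro-aldol under the amine base, which would erode the anti selectivity or the α-configuration. The fallback sets out from 2 and comes back at 25, making the carbon–carbon bond by allylboration instead of an enolate aldol. Suzuki–Miyaura vinylation of 2 (potassium vinyltrifluoroborate, PdCl2(dppf), Cs2CO3) should give methyl 4-(benzyloxy)-3-ethenyl-5-methoxybenzoate F1. Cross-metathesis with allylboronic acid pinacol ester (second-generation Grubbs catalyst) should give the E allylic boronate methyl 4-(benzyloxy)-3-methoxy-5-[(1E)-3-(4,4,5,5-tetramethyl-1,3,2-dioxaborolan-2-yl)prop-1-en-1-yl]benzoate F2. Its addition to 8 under a chiral phosphoric acid (TRIP, the antipode that gives the 1S carbinol) passes through a closed chair, so the E boronate should give the anti homoallylic alcohol methyl 4-(benzyloxy)-3-{(1S,2R)-1-[4-(benzyloxy)-3-methoxyphenyl]-1-hydroxybut-3-en-2-yl}-5-methoxybenzoate F3. Ozonolysis with NaBH4 work-up should give methyl 4-(benzyloxy)-3-{(1S,2S)-1-[4-(benzyloxy)-3-methoxyphenyl]-1,3-dihydroxypropan-2-yl}-5-methoxybenzoate F4, which LiAlH4 reduces to 25.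

2. Step 8 (ring closure). The processes at risk are intermolecular capture of the quinone methide, acid-induced loss of the hydroxymethyl carbon as formaldehyde with stilbene formation, and incomplete trans selectivity. The fallback sets out from 11 and comes back at 14, closing the same O–C bond under neutral Mitsunobu conditions with the primary alcohol masked. Selective silylation of the primary hydroxyl of 11 (tBuMe2SiCl, imidazole) should give methyl 4-(benzyloxy)-3-{(1S,2R)-1-[4-(benzyloxy)-3-methoxyphenyl]-3-[(tert-butyldimethylsilyl)oxy]-1-hydroxypropan-2-yl}-5-methoxybenzoate F5. Hydrogenolysis (H2, Pd/C) should give methyl 3-{(1S,2R)-3-[(tert-butyldimethylsilyl)oxy]-1-hydroxy-1-(4-hydroxy-3-methoxyphenyl)propan-2-yl}-4-hydroxy-5-methoxybenzoate F6. PPh3 and diisopropyl azodicarboxylate should then close it to methyl (2S,3R)-3-{[(tert-butyldimethylsilyl)oxy]methyl}-2-(4-hydroxy-3-methoxyphenyl)-7-methoxy-2,3-dihydro-1-benzofuran-5-carboxylate F7; the free para-hydroxyl makes the displacement ionisation-like, so the trans isomer is again expected. Bu4NF then gives 14.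

3. Step 20 (global hydrogenolysis). The process at risk is over-reduction: hydrogenolytic loss of the benzylic oxygen on the ring A carbinol while it is still part of the acetal, or opening of the dihydrobenzofuran at the C2–O1 bond, before all benzyl groups are gone. The fallback sets out from 29 and comes back at 30, removing the acetal by hydrolysis so that hydrogenolysis only has benzyl ethers to cleave. Aqueous AcOH (80%, 40 °C) should give (3R,4R)-3-{4-(benzyloxy)-3-[(1S,2S)-1-[4-(benzyloxy)-3-methoxyphenyl]-1,3-dihydroxypropan-2-yl]-5-methoxybenzyl}-4-({(2S,3R)-2-[4-(benzyloxy)-3-methoxyphenyl]-3-[(benzyloxy)methyl]-7-methoxy-2,3-dihydro-1-benzofuran-5-yl}methyl)oxolan-2-one F8; its ring B phenol is still benzylated, so the open unit cannot cyclise under the acid. A short hydrogenolysis (H2, Pd(OH)2 on carbon, EtOAc) then gives 30.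

Further compounds

F1 | step 15 | methyl 4-(benzyloxy)-3-ethenyl-5-methoxybenzoate | COC(=O)c1cc(C=C)c(OCc2ccccc2)c(OC)c1
F2 | step 15 | methyl 4-(benzyloxy)-3-methoxy-5-[(1E)-3-(4,4,5,5-tetramethyl-1,3,2-dioxaborolan-2-yl)prop-1-en-1-yl]benzoate | COC(=O)c1cc(/C=C/CB2OC(C)(C)C(C)(C)O2)c(OCc2ccccc2)c(OC)c1
F3 | step 15 | methyl 4-(benzyloxy)-3-{(1S,2R)-1-[4-(benzyloxy)-3-methoxyphenyl]-1-hydroxybut-3-en-2-yl}-5-methoxybenzoate | COc1cc([C@@H](O)[C@H](C=C)c2cc(C(=O)OC)cc(OC)c2OCc2ccccc2)ccc1OCc1ccccc1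
F4 | step 15 | methyl 4-(benzyloxy)-3-{(1S,2S)-1-[4-(benzyloxy)-3-methoxyphenyl]-1,3-dihydroxypropan-2-yl}-5-methoxybenzoate | COc1cc([C@@H](O)[C@H](CO)c2cc(C(=O)OC)cc(OC)c2OCc2ccccc2)ccc1OCc1ccccc1
F5 | step 8 | methyl 4-(benzyloxy)-3-{(1S,2R)-1-[4-(benzyloxy)-3-methoxyphenyl]-3-[(tert-butyldimethylsilyl)oxy]-1-hydroxypropan-2-yl}-5-methoxybenzoate | COc1cc([C@@H](O)[C@@H](CO[Si](C)(C)C(C)(C)C)c2cc(C(=O)OC)cc(OC)c2OCc2ccccc2)ccc1OCc1ccccc1
F6 | step 8 | methyl 3-{(1S,2R)-3-[(tert-butyldimethylsilyl)oxy]-1-hydroxy-1-(4-hydroxy-3-methoxyphenyl)propan-2-yl}-4-hydroxy-5-methoxybenzoate | COc1cc([C@@H](O)[C@@H](CO[Si](C)(C)C(C)(C)C)c2cc(C(=O)OC)cc(OC)c2O)ccc1O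
F7 | step 8 | methyl (2S,3R)-3-{[(tert-butyldimethylsilyl)oxy]methyl}-2-(4-hydroxy-3-methoxyphenyl)-7-methoxy-2,3-dihydro-1-benzofuran-5-carboxylate | COC(=O)c1cc(OC)c2c(c1)[C@H](CO[Si](C)(C)C(C)(C)C)[C@@H](c1ccc(O)c(OC)c1)O2
F8 | step 20 | (3R,4R)-3-{4-(benzyloxy)-3-[(1S,2S)-1-[4-(benzyloxy)-3-methoxyphenyl]-1,3-dihydroxypropan-2-yl]-5-methoxybenzyl}-4-({(2S,3R)-2-[4-(benzyloxy)-3-methoxyphenyl]-3-[(benzyloxy)methyl]-7-methoxy-2,3-dihydro-1-benzofuran-5-yl}methyl)oxolan-2-one | COc1cc([C@@H](O)[C@H](CO)c2cc(C[C@H]3C(=O)OC[C@@H]3Cc3cc(OC)c4c(c3)[C@H](COCc3ccccc3)[C@@H](c3ccc(OCc5ccccc5)c(OC)c3)O4)cc(OC)c2OCc2ccccc2)ccc1OCc1ccccc1
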